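**Retrosynthetic overview**
1. The strategy rests on ring B (C-5a, C-6, C-7, C-8, C-9, C-9a): it carries only the furan fusion (O-5 on C-5a, C-9b on C-9a) and the ethylene chain on C-7, so it is the sum of three alkynes: ArO–C≡CH (C-5a/C-6), the butynyl C≡CH of the ring-C arm (C-7/C-8) and Ar–C≡C–SiMe3 (C-9a/C-9).
2. Key disconnection: Rh(I) [2+2+2] of open-chain triyne 20 forms C-5a–C-9a, C-6–C-7 and C-8–C-9, closing the furan, ring B and the 18-membered ring together as the last ring-forming event; SiMe3 on C-9 steers the chain to C-7 and is then removed.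
3. Triyne 20 comes from salicylaldehyde 12: phenol → dichlorovinyl ether → ethynyl ether; CHO → alkyne → silylalkyne; ester arm → aldehyde → dibromoalkene → butynyl.
4. 12 comes from bibenzyl ester 9 by Vilsmeier formylation and chelation-controlled demethylation; 9 by Wittig/hydrogenation from phosphonium salt 6 and aldehyde 4, the latter by SNAr of methyl isoferulate on 4-fluorobenzaldehyde.
5. Rings A, C and D are bought as arenes; after step 14 only protodesilylation and demethylation remain.

Key step: step 14

Remark: the target has no stereocentre and its SMILES no stereodescriptor, so the macrocycle is taken as conformationally mobile and a racemic ligand is used; locants follow dibenzofuran numbering (ring A = C-1 to C-4a and C-9b, ring B = C-5a to C-9a), ring C is the catechol ring and ring D the para-phenylene ring.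

**Step 1**
Reactants: 1 isovanillin
Product: 2 methyl (E)-3-(3-hydroxy-4-methoxyphenyl)prop-2-enoate (methyl isoferulate)
Conditions: Ph3P=CHCO2Me (1.1 equiv), toluene, 80 °C
Reagents that add atoms: methyl (triphenylphosphoranylidene)acetate, COC(=O)C=P(c1ccccc1)(c1ccccc1)c1ccccc1
Why: Wittig olefination with a stabilised ylide tolerates the free phenol and gives the (E)-cinnamate, whose ester carbon is the future C-7.

**Step 2**
Reactants: 2 methyl isoferulate; 3 4-fluorobenzaldehyde
Product: 4 methyl (E)-3-[3-(4-formylphenoxy)-4-methoxyphenyl]prop-2-enoate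
Conditions: K2CO3, DMF, 120 °C
Reagents that add atoms: none
Why: SNAr of the phenoxide on the para-formyl-activated fluoroarene forms the diaryl ether, the cinnamate being inert to carbonate.

**Step 3**
Reactants: 5 3,5-dimethoxybenzyl bromide
Product: 6 (3,5-dimethoxybenzyl)triphenylphosphonium bromide
Conditions: PPh3, toluene, reflux
Reagents that add atoms: triphenylphosphine, c1ccc(cc1)P(c1ccccc1)c1ccccc1
Why: SN2 quaternisation of triphenylphosphine by a benzylic bromide.

**Step 4**
Reactants: 6 (3,5-dimethoxybenzyl)triphenylphosphonium bromide; 4 methyl (E)-3-[3-(4-formylphenoxy)-4-methoxyphenyl]prop-2-enoate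
Product: 8 methyl (E)-3-[3-[4-[2-(3,5-dimethoxyphenyl)ethenyl]phenoxy]-4-methoxyphenyl]prop-2-enoate (stilbene C=C as E/Z mixture), via phosphonium ylide 7 (not isolated)
Conditions: NaHMDS, THF, 0 °C; then 4, −78 °C → rt
Reagents that add atoms: none
Why: Wittig olefination of the only aldehyde by the preformed semistabilised ylide; the stilbene geometry is irrelevant because both C=C bonds are hydrogenated next.

**Step 5**
Reactants: 8 stilbene cinnamate
Product: 9 methyl 3-[3-[4-[2-(3,5-dimethoxyphenyl)ethyl]phenoxy]-4-methoxyphenyl]propanoate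
Conditions: H2 (1 atm), 10% Pd/C, EtOAc, rt
Reagents that add atoms: none
Why: Heterogeneous hydrogenation saturates the stilbene and cinnamate C=C bonds in one operation without touching the diaryl ether, the methyl ethers or the ester.

**Step 6**
Reactants: 9 bibenzyl ester
Product: 11 methyl 3-[3-[4-[2-(2-formyl-3,5-dimethoxyphenyl)ethyl]phenoxy]-4-methoxyphenyl]propanoate, via iminium chloride 10 (not isolated)
Conditions: POCl3, DMF, 0 → 60 °C; then aq. NaOAc
Reagents that add atoms: N,N-dimethylformamide, CN(C)C=O; water, O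
Why: Vilsmeier–Haack formylation should attack only the 1,3-dimethoxy-activated ring A, ortho to the alkyl chain and para to one methoxy group as with 5-alkylresorcinol dimethyl ethers; a minor isomer formylated between the two methoxy groups would be removed by chromatography.

**Step 7**
Reactants: 11 ring-A aldehyde
Product: 12 methyl 3-[3-[4-[2-(2-formyl-3-hydroxy-5-methoxyphenyl)ethyl]phenoxy]-4-methoxyphenyl]propanoate
Conditions: BCl3 (1.5 equiv), CH2Cl2, −78 → 0 °C; then H2O
Reagents that add atoms: none
Why: Chelation-controlled demethylation: BCl3 bound to the formyl oxygen cleaves only the ortho methoxy group and should spare the para methoxy group, the ring-C anisole and the methyl ester.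

**Step 8**
Reactants: 12 salicylaldehyde; 13 trichloroethylene
Product: 14 methyl 3-[3-[4-[2-[3-[(E)-1,2-dichloroethenyl]oxy-2-formyl-5-methoxyphenyl]ethyl]phenoxy]-4-methoxyphenyl]propanoate
Conditions: ClCH=CCl2 (3 equiv), K2CO3, DMF, 70 °C
Reagents that add atoms: none
Why: Carbonate generates dichloroacetylene from trichloroethylene and the phenoxide adds anti across it, the standard route to aryl (E)-1,2-dichlorovinyl ethers; aldehyde and ester are inert under these conditions.

**Step 9**
Reactants: 14 dichlorovinyl ether aldehyde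
Product: 15 methyl 3-[3-[4-[2-[3-[(E)-1,2-dichloroethenyl]oxy-2-ethynyl-5-methoxyphenyl]ethyl]phenoxy]-4-methoxyphenyl]propanoate
Conditions: dimethyl (1-diazo-2-oxopropyl)phosphonate, K2CO3, MeOH/THF, 0 °C → rt
Reagents that add atoms: dimethyl (1-diazo-2-oxopropyl)phosphonate, CC(=O)C(=[N+]=[N-])P(=O)(OC)OC
Why: Seyferth–Gilbert homologation with the Ohira–Bestmann reagent converts the aryl aldehyde into the terminal alkyne under carbonate/methanol, in which the methyl ester exchanges degenerately and the dichlorovinyl ether is stable.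

**Step 10**
Reactants: 15 aryl alkyne ester
Product: 16 3-[3-[4-[2-[3-[(E)-1,2-dichloroethenyl]oxy-2-ethynyl-5-methoxyphenyl]ethyl]phenoxy]-4-methoxyphenyl]propanal
Conditions: DIBAL-H (1.1 equiv), CH2Cl2, −78 °C; aq. Rochelle salt
Reagents that add atoms: none
Why: Partial ester reduction: at −78 °C the tetrahedral aluminium hemiacetal persists until work-up, and neither the alkyne nor the dichlorovinyl ether is reduced at this temperature.

**Step 11**
Reactants: 16 aldehyde
Product: 17 4-(4,4-dibromobut-3-enyl)-2-[4-[2-[3-[(E)-1,2-dichloroethenyl]oxy-2-ethynyl-5-methoxyphenyl]ethyl]phenoxy]-1-methoxybenzene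
Conditions: CBr4, PPh3, CH2Cl2, 0 °C
Reagents that add atoms: carbon tetrabromide, BrC(Br)(Br)Br
Why: Ramirez dibromoolefination (first stage of the Corey–Fuchs reaction) under neutral conditions masks the future C-7/C-8 alkyne as a 1,1-dibromoalkene, which is inert in the next step.

**Step 12**
Reactants: 17 dibromoalkene with terminal aryl alkyne
Product: 18 [2-[2-[4-[5-(4,4-dibromobut-3-enyl)-2-methoxyphenoxy]phenyl]ethyl]-6-[(E)-1,2-dichloroethenyl]oxy-4-methoxyphenyl]ethynyl-trimethylsilane
Conditions: Zn(OTf)2 (20 mol%), TMSOTf, Et3N, CH2Cl2, rt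
Reagents that add atoms: trimethylsilyl triflate, C[Si](C)(C)OS(=O)(=O)C(F)(F)F
Why: Zinc-catalysed electrophilic C-silylation of a terminal alkyne via the zinc acetylide needs only Et3N as base, so the two halovinyl groups, which react with lithium bases, are untouched and the only terminal alkyne present is silylated.

**Step 13**
Reactants: 18 silylalkyne with both halovinyl groups
Product: 20 [2-[2-[4-[5-(but-3-ynyl)-2-methoxyphenoxy]phenyl]ethyl]-6-ethynyloxy-4-methoxyphenyl]ethynyl-trimethylsilane (triyne; used at once), via dilithium bis-acetylide 19 (not isolated)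
Conditions: n-BuLi (5 equiv), THF, −78 → −40 °C; then sat. aq. NH4Cl, −78 °C
Reagents that add atoms: none
Why: n-BuLi converts both halovinyl groups into lithium acetylides (dehydrochlorination and Cl/Li exchange at the dichlorovinyl ether as in the standard ynol ether synthesis, and the second stage of the Corey–Fuchs reaction at the dibromoalkene), and buffered protonation gives the two terminal alkynes while the C-silyl alkyne is inert to n-BuLi at low temperature.

**Step 14**
Reactants: 20 triyne
Product: 21 9-trimethylsilyl asterelin A dimethyl ether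
Conditions: [Rh(cod)2]BF4/rac-H8-BINAP (10 mol%, H2-activated), (CH2Cl)2, 20 added over 12 h to 1 mM, rt → 60 °C
Reagents that add atoms: none
Why: Cationic Rh(I) couples the two alkynes on ring A oxidatively (C-5a to C-9a) to a rhodacyclopentadiene fused to the new furan, with rhodium on C-6 and on the silylated C-9; the tethered butynyl alkyne then inserts and reductive elimination forms C-6 to C-7 and C-8 to C-9. The closest known reactions are the Rh(I)/bisphosphine [2+2+2] cycloaddition of phenol-linked 1,6-diynes (2-alkynylaryl ethynyl ethers) with alkynes to dibenzofurans and the intramolecular Rh-catalysed cyclotrimerisation of tethered triynes to cyclophanes. The furan closes as the five-membered ring of the 1,6-diyne across the O–C(aryl)=C(aryl) tether, ring B closes by the cyclotrimerisation itself, and the 18-membered ring closes in the same event by delivery of the terminal alkyne through its 13-atom tether, which is why slow addition to high dilution is used. No stereocentre is formed. The step needs the chain on C-7 and not C-8: the SiMe3 group on C-9 disfavours coupling of the substituted alkyne carbon next to it, so the CH terminus should bond to C-9, and the silyl group also suppresses self-trimerisation at that alkyne.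

**Step 15**
Reactants: 21 9-trimethylsilyl asterelin A dimethyl ether
Product: 22 asterelin A dimethyl ether
Conditions: TFA/CH2Cl2 (1:4), 0 °C → rt
Reagents that add atoms: none
Why: Electrophilic ipso-protodesilylation of an aryl silane; protonation at C-9 is assisted by the β-silicon effect, by conjugation of the arenium ion through C-9a with the oxygenated ring A, and by relief of the C-1/C-9 bay strain.

**Step 16**
Reactants: 22 asterelin A dimethyl ether
Product: 23 asterelin A
Conditions: BBr3 (6 equiv), CH2Cl2, −78 → 0 °C; then MeOH, H2O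
Reagents that add atoms: none
Why: BBr3 cleaves both aryl methyl ethers by bromide attack on the O-methyl carbon of the boron-complexed ether, whereas the diaryl ether and dibenzofuran C–O bonds offer no sp3 carbon and should remain.

**Compound list**
1 | isovanillin | COc1ccc(C=O)cc1O | starting material
2 | methyl (E)-3-(3-hydroxy-4-methoxyphenyl)prop-2-enoate | COC(=O)/C=C/c1ccc(OC)c(O)c1 | intermediate
3 | 4-fluorobenzaldehyde | O=Cc1ccc(F)cc1 | starting material
4 | methyl (E)-3-[3-(4-formylphenoxy)-4-methoxyphenyl]prop-2-enoate | COC(=O)/C=C/c1ccc(OC)c(Oc2ccc(C=O)cc2)c1 | intermediate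
5 | 3,5-dimethoxybenzyl bromide | COc1cc(CBr)cc(OC)c1 | starting material
6 | (3,5-dimethoxybenzyl)triphenylphosphonium bromide | COc1cc(C[P+](c2ccccc2)(c2ccccc2)c2ccccc2)cc(OC)c1.[Br-] | intermediate
7 | (3,5-dimethoxybenzylidene)triphenylphosphorane | COc1cc(C=P(c2ccccc2)(c2ccccc2)c2ccccc2)cc(OC)c1 | intermediate
8 | methyl (E)-3-[3-[4-[2-(3,5-dimethoxyphenyl)ethenyl]phenoxy]-4-methoxyphenyl]prop-2-enoate (stilbene E/Z mixture) | COC(=O)/C=C/c1ccc(OC)c(Oc2ccc(C=Cc3cc(OC)cc(OC)c3)cc2)c1 | intermediate
9 | methyl 3-[3-[4-[2-(3,5-dimethoxyphenyl)ethyl]phenoxy]-4-methoxyphenyl]propanoate | COC(=O)CCc1ccc(OC)c(Oc2ccc(CCc3cc(OC)cc(OC)c3)cc2)c1 | intermediate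
10 | dimethyliminium chloride of 9 at the ring-A carbon between the chain and a methoxy group | COC(=O)CCc1ccc(OC)c(Oc2ccc(CCc3cc(OC)cc(OC)c3C=[N+](C)C)cc2)c1.[Cl-] | intermediate
11 | methyl 3-[3-[4-[2-(2-formyl-3,5-dimethoxyphenyl)ethyl]phenoxy]-4-methoxyphenyl]propanoate | COC(=O)CCc1ccc(OC)c(Oc2ccc(CCc3cc(OC)cc(OC)c3C=O)cc2)c1 | intermediate
12 | methyl 3-[3-[4-[2-(2-formyl-3-hydroxy-5-methoxyphenyl)ethyl]phenoxy]-4-methoxyphenyl]propanoate | COC(=O)CCc1ccc(OC)c(Oc2ccc(CCc3cc(OC)cc(O)c3C=O)cc2)c1 | intermediate
13 | trichloroethylene | ClC=C(Cl)Cl | starting material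
14 | methyl 3-[3-[4-[2-[3-[(E)-1,2-dichloroethenyl]oxy-2-formyl-5-methoxyphenyl]ethyl]phenoxy]-4-methoxyphenyl]propanoate | COC(=O)CCc1ccc(OC)c(Oc2ccc(CCc3cc(OC)cc(O/C(Cl)=C\Cl)c3C=O)cc2)c1 | intermediate
15 | methyl 3-[3-[4-[2-[3-[(E)-1,2-dichloroethenyl]oxy-2-ethynyl-5-methoxyphenyl]ethyl]phenoxy]-4-methoxyphenyl]propanoate | COC(=O)CCc1ccc(OC)c(Oc2ccc(CCc3cc(OC)cc(O/C(Cl)=C\Cl)c3C#C)cc2)c1 | intermediate
16 | 3-[3-[4-[2-[3-[(E)-1,2-dichloroethenyl]oxy-2-ethynyl-5-methoxyphenyl]ethyl]phenoxy]-4-methoxyphenyl]propanal | O=CCCc1ccc(OC)c(Oc2ccc(CCc3cc(OC)cc(O/C(Cl)=C\Cl)c3C#C)cc2)c1 | intermediate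
17 | 4-(4,4-dibromobut-3-enyl)-2-[4-[2-[3-[(E)-1,2-dichloroethenyl]oxy-2-ethynyl-5-methoxyphenyl]ethyl]phenoxy]-1-methoxybenzene | BrC(Br)=CCCc1ccc(OC)c(Oc2ccc(CCc3cc(OC)cc(O/C(Cl)=C\Cl)c3C#C)cc2)c1 | intermediate
18 | [2-[2-[4-[5-(4,4-dibromobut-3-enyl)-2-methoxyphenoxy]phenyl]ethyl]-6-[(E)-1,2-dichloroethenyl]oxy-4-methoxyphenyl]ethynyl-trimethylsilane | BrC(Br)=CCCc1ccc(OC)c(Oc2ccc(CCc3cc(OC)cc(O/C(Cl)=C\Cl)c3C#C[Si](C)(C)C)cc2)c1 | intermediate
19 | dilithium bis-acetylide of 20 (lithium on the ethynyl ether and butynyl termini) | [Li]C#CCCc1ccc(OC)c(Oc2ccc(CCc3cc(OC)cc(OC#C[Li])c3C#C[Si](C)(C)C)cc2)c1 | intermediate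
20 | [2-[2-[4-[5-(but-3-ynyl)-2-methoxyphenoxy]phenyl]ethyl]-6-ethynyloxy-4-methoxyphenyl]ethynyl-trimethylsilane | C#CCCc1ccc(OC)c(Oc2ccc(CCc3cc(OC)cc(OC#C)c3C#C[Si](C)(C)C)cc2)c1 | intermediate
21 | 9-trimethylsilyl asterelin A dimethyl ether | COc1cc2c3c(c1)oc1cc(cc([Si](C)(C)C)c13)CCc1ccc(OC)c(c1)Oc1ccc(cc1)CC2 | intermediate
22 | asterelin A dimethyl ether | COc1cc2c3c(c1)oc1cc(ccc13)CCc1ccc(OC)c(c1)Oc1ccc(cc1)CC2 | intermediate
23 | asterelin A | Oc1cc2c3c(c1)oc1cc(ccc13)CCc1ccc(O)c(c1)Oc1ccc(cc1)CC2 | target

**Totals**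
Total step count: 16. Longest linear sequence: 15 (steps 1, 2 and 4 to 16; step 3 is a one-step branch).

**Steps most likely to fail**

Step 14. The two terminal alkynes may oligomerise or cyclotrimerise intermolecularly faster than the strained 18-membered ring closes, because the silylated alkyne terminus, flanked by two ortho substituents and bound for the bay position, may be slow to enter the rhodacycle; insertion in the opposite sense (chain on C-8) is the second failure path. Fallback: the silyl steering group is given up. Setting out from 17, n-BuLi (6 equiv, THF, −78 → −40 °C) and NH4Cl would give the all-terminal triyne F1. The same Rh(I)-catalysed cyclotrimerisation under high dilution would then lead without bay strain directly to 22, where the route is rejoined and step 15 is skipped. Regiocontrol then rests on the tether alone, so the 17-membered C-8 isomer would have to be separated.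

Step 13. Four organolithium events on one substrate may leave one halovinyl site unconverted, allow attack at silicon, or lose the labile aryl ethynyl ether during work-up. Fallback: the two unveilings are separated. Setting out from 15, zinc-catalysed silylation (Zn(OTf)2, TMSOTf, Et3N) would give the silylalkyne ester F2. DIBAL-H at −78 °C would give the aldehyde F3. Colvin homologation with lithiated trimethylsilyldiazomethane (TMSCHN2, LDA, THF, −78 → 0 °C) would give the terminal butynyl compound F4. n-BuLi (3.3 equiv) then has only the dichlorovinyl ether to convert and, after NH4Cl, would return to 20.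

Step 15. Ipso-protonation at C-9 may be slow compared with reversible protonation of the electron-rich ring A, and forcing acid could open transannular electrophilic substitution or ether cleavage in the strained macrocycle. Fallback: silicon is removed through boron. Setting out from 21, excess BBr3 (CH2Cl2, −78 °C → rt) would effect ipso-borodesilylation together with both demethylations and, after aqueous work-up, give the boronic acid F5 (9-borono asterelin A). Protodeboronation in hot aqueous acetic acid would return to the route at 23.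

**Further compounds**
F1 | step 14 | 2-[4-[2-(2-ethynyl-3-ethynyloxy-5-methoxyphenyl)ethyl]phenoxy]-4-(but-3-ynyl)-1-methoxybenzene | C#CCCc1ccc(OC)c(Oc2ccc(CCc3cc(OC)cc(OC#C)c3C#C)cc2)c1
F2 | step 13 | methyl 3-[3-[4-[2-[3-[(E)-1,2-dichloroethenyl]oxy-5-methoxy-2-(trimethylsilylethynyl)phenyl]ethyl]phenoxy]-4-methoxyphenyl]propanoate | COC(=O)CCc1ccc(OC)c(Oc2ccc(CCc3cc(OC)cc(O/C(Cl)=C\Cl)c3C#C[Si](C)(C)C)cc2)c1
F3 | step 13 | 3-[3-[4-[2-[3-[(E)-1,2-dichloroethenyl]oxy-5-methoxy-2-(trimethylsilylethynyl)phenyl]ethyl]phenoxy]-4-methoxyphenyl]propanal | O=CCCc1ccc(OC)c(Oc2ccc(CCc3cc(OC)cc(O/C(Cl)=C\Cl)c3C#C[Si](C)(C)C)cc2)c1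
F4 | step 13 | [2-[2-[4-[5-(but-3-ynyl)-2-methoxyphenoxy]phenyl]ethyl]-6-[(E)-1,2-dichloroethenyl]oxy-4-methoxyphenyl]ethynyl-trimethylsilane | C#CCCc1ccc(OC)c(Oc2ccc(CCc3cc(OC)cc(O/C(Cl)=C\Cl)c3C#C[Si](C)(C)C)cc2)c1
F5 | step 15 | 9-borono asterelin A (boronic acid on C-9 and both phenols free) | Oc1cc2c3c(c1)oc1cc(cc(B(O)O)c13)CCc1ccc(O)c(c1)Oc1ccc(cc1)CC2
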